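**Plan**

- Retrosynthesis cuts (a) the C8–C(=O) bond (aryllithium plus a cinnamoyl N-methoxy-N-methylamide), (b) the C3–H bond (back to the chroman-3-one), (c) the C4–C4a bond with reconnection of C4a to C3 (back to a 3-methylene-2,3-dihydrobenzofuran, one ring atom fewer), and (d) the C=CH2 bond and the two bonds from the ring carbonyl and the CMe2 carbon to ring A and its oxygen (back to phloroglucinol and 2-bromo-2-methylpropanoyl bromide).
- Forward: ring A is bought; the five-membered furanone ring is closed first (Friedel–Crafts acylation, then O-alkylation), methylenated, and enlarged to the six-membered pyranone ring by an oxidative 1,2-aryl shift; the chalcone chain is joined last by directed lithiation at C8 and acylation.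
- Enabling feature: C4a of ring A lies ortho/para to three oxygens (O1, O5, O7) and so migrates very readily, while C2 is quaternary (gem-dimethyl), so the precursor alkene cannot aromatise to a benzofuran and C2 is a poor competing migrating group; the inserted CH2 therefore becomes C4 and the oxygen ends at C3.
- Stereochemistry: the only stereocentre, C3 (R), comes from a CBS reduction of the C3 ketone, whose faces are told apart by quaternary C2 against the C4 methylene; the (E)-alkene comes from a Horner–Wadsworth–Emmons reaction.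
- Regiochemistry on ring A: symmetry of phloroglucinol, chelation-controlled mono-methylation, and a bulky silyl ether at O5 that leaves C8 as the site of lithiation.

Key step: step 5

Remark: compounds 11 and 12 are taken as purchased; chroman numbering (O1, C2, C3, C4, C4a, C5–C8, C8a) is used for six-membered-ring compounds and benzofuran numbering (O1, C2, C3, C3a, C4–C7, C7a) for the five-membered precursors.

**Route**

Step 1
Reactants: 1 phloroglucinol (benzene-1,3,5-triol); 2 2-bromo-2-methylpropanoyl bromide
Product: 4 4,6-dihydroxy-2,2-dimethyl-1-benzofuran-3(2H)-one, via aryl bromoketone 3 (not isolated)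
Conditions: AlCl3 (3.5 equiv), CH2Cl2/PhNO2, 0 °C → 40 °C; aqueous quench; crude 3, NaOAc, EtOH, reflux
Reagents that add atoms: none
Why: Friedel–Crafts C-acylation of the symmetric triol (all positions equivalent) should give the ortho-hydroxyaryl α-bromo ketone, whose phenoxide then displaces the tertiary α-keto bromide in a 5-exo-tet O-alkylation, the standard entry to 2,2-dimethylbenzofuran-3-ones.

Step 2
Reactants: 4 4,6-dihydroxy-2,2-dimethyl-1-benzofuran-3(2H)-one
Product: 5 4-hydroxy-6-methoxy-2,2-dimethyl-1-benzofuran-3(2H)-one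
Conditions: Me2SO4 (1.0 equiv), K2CO3 (1.1 equiv), acetone, rt
Reagents that add atoms: dimethyl sulfate, COS(=O)(=O)OC
Why: Williamson O-methylation should take place at the 6-OH, which is para to the carbonyl and the more acidic, unchelated hydroxyl, while the 4-OH is held by a hydrogen bond to the peri carbonyl, as in the selective 7-O-alkylation of 5,7-dihydroxychromanones.

Step 3
Reactants: 5 4-hydroxy-6-methoxy-2,2-dimethyl-1-benzofuran-3(2H)-one
Product: 6 6-methoxy-2,2-dimethyl-4-[(triisopropylsilyl)oxy]-1-benzofuran-3(2H)-one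
Conditions: TIPSOTf (1.2 equiv), 2,6-lutidine, CH2Cl2, 0 °C → rt
Reagents that add atoms: triisopropylsilyl trifluoromethanesulfonate, CC(C)[Si](OS(=O)(=O)C(F)(F)F)(C(C)C)C(C)C
Why: Silyl ether formation with the reactive triflate should overcome the chelated, hindered phenol, and the bulky group later protects the phenol against base and organolithium and shields its ortho position.

Step 4
Reactants: 6 6-methoxy-2,2-dimethyl-4-[(triisopropylsilyl)oxy]-1-benzofuran-3(2H)-one
Product: 7 [(6-methoxy-2,2-dimethyl-3-methylidene-2,3-dihydro-1-benzofuran-4-yl)oxy]triisopropylsilane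
Conditions: Ph3PCH3Br (3 equiv), KN(SiMe3)2 (2.8 equiv), toluene, 0 °C → 90 °C
Reagents that add atoms: methylidenetriphenylphosphorane (from methyltriphenylphosphonium bromide), C=P(c1ccccc1)(c1ccccc1)c1ccccc1
Why: Wittig methylenation should succeed under forcing conditions because the ketone is non-enolisable (C2 is quaternary), and the same quaternary carbon keeps the new double bond exocyclic.

Step 5
Reactants: 7 [(6-methoxy-2,2-dimethyl-3-methylidene-2,3-dihydro-1-benzofuran-4-yl)oxy]triisopropylsilane
Product: 8 7-methoxy-2,2-dimethyl-5-[(triisopropylsilyl)oxy]-2H-chromen-3(4H)-one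
Conditions: PhI(OH)OTs (1.05 equiv), MeOH/H2O 95:5, −20 °C → rt; used directly in step 6 under inert gas
Reagents that add atoms: water, O
Why: The electron-rich exocyclic styrene should attack the trivalent iodine of PhI(OH)OTs at its CH2 terminus, methanol or water caps the C3 benzylic cation, and loss of iodobenzene from the primary C–I bond is assisted by a 1,2-shift of the aryl carbon C3a from C3 to the exocyclic carbon through a phenonium-type bridge, leaving an oxocarbenium ion at C3 that is hydrolysed to the ketone. The closest known reaction type is the oxidative ring expansion of 1-methylene-benzocycloalkanes to β-benzocycloalkenones with PhI(OH)OTs or Tl(NO3)3, a semipinacol-type process used on indanone- and tetralone-derived alkenes. No ring is closed by cyclisation: the six-membered pyranone ring arises from the five-membered furan ring by insertion of the exocyclic CH2 between C3 and C3a, so the new methylene is C4 and the oxygen-bearing carbon is C3 of the chroman without ambiguity. No stereocentre is formed; C3 emerges as a prochiral carbonyl carbon that step 6 reduces enantioselectively. The step needs migration of the aryl carbon and not of C2, and attack of the iodane on the alkene and not on ring A: the first is secured by the three oxygen donors ortho and para to the migrating carbon and by C2 being a quaternary, inductively deactivated α-oxygenated carbon, the second by the enol-ether-like nucleophilicity of the alkene, the low temperature and the bulky silyl ether next to C5.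

Step 6
Reactants: 8 7-methoxy-2,2-dimethyl-5-[(triisopropylsilyl)oxy]-2H-chromen-3(4H)-one
Product: 9 (3R)-7-methoxy-2,2-dimethyl-5-[(triisopropylsilyl)oxy]-3,4-dihydro-2H-chromen-3-ol
Conditions: (S)-1-methyl-3,3-diphenyl-tetrahydro-1H,3H-pyrrolo[1,2-c][1,3,2]oxazaborole ((S)-Me-CBS, 0.15 equiv), BH3·SMe2, THF, −20 °C; MeOH quench
Reagents that add atoms: none
Why: In the CBS reduction the quaternary C2 acts as the large group and the C4 methylene as the small one, so the (S)-catalyst should deliver hydride to the Si face of C3 and give the (3R)-alcohol, by analogy with tert-alkyl and aryl ketones that give (R)-alcohols with this catalyst.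

Step 7
Reactants: 9 (3R)-7-methoxy-2,2-dimethyl-5-[(triisopropylsilyl)oxy]-3,4-dihydro-2H-chromen-3-ol
Product: 10 tert-butyl{[(3R)-7-methoxy-2,2-dimethyl-5-[(triisopropylsilyl)oxy]-3,4-dihydro-2H-chromen-3-yl]oxy}dimethylsilane
Conditions: TBSOTf (1.3 equiv), 2,6-lutidine, CH2Cl2, 0 °C
Reagents that add atoms: tert-butyldimethylsilyl trifluoromethanesulfonate, CC(C)(C)[Si](C)(C)OS(=O)(=O)C(F)(F)F
Why: Silylation with the triflate should protect the hindered secondary alcohol next to the quaternary carbon without touching the stereocentre, masking the acidic O–H before the lithiation.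

Step 8
Reactants: 11 4-[(tert-butyldimethylsilyl)oxy]benzaldehyde; 12 diethyl {2-[methoxy(methyl)amino]-2-oxoethyl}phosphonate
Product: 13 (2E)-3-{4-[(tert-butyldimethylsilyl)oxy]phenyl}-N-methoxy-N-methylprop-2-enamide
Conditions: NaH, THF, 0 °C → rt
Reagents that add atoms: none
Why: The Horner–Wadsworth–Emmons reaction of a stabilised phosphonate with an aryl aldehyde should give the (E)-enamide under thermodynamic control of the oxaphosphetane.

Step 9
Reactants: 10 tert-butyl{[(3R)-7-methoxy-2,2-dimethyl-5-[(triisopropylsilyl)oxy]-3,4-dihydro-2H-chromen-3-yl]oxy}dimethylsilane; 13 (2E)-3-{4-[(tert-butyldimethylsilyl)oxy]phenyl}-N-methoxy-N-methylprop-2-enamide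
Product: 15 (2E)-1-{(3R)-3-[(tert-butyldimethylsilyl)oxy]-7-methoxy-2,2-dimethyl-5-[(triisopropylsilyl)oxy]-3,4-dihydro-2H-chromen-8-yl}-3-{4-[(tert-butyldimethylsilyl)oxy]phenyl}prop-2-en-1-one, via 8-lithiochroman 14 (not isolated)
Conditions: n-BuLi (1.3 equiv), TMEDA, Et2O, 0 °C → rt; then 13, THF, −78 °C → 0 °C; then H2O
Reagents that add atoms: n-butyllithium, [Li]CCCC (its lithium stands in 14 only)
Why: Directed ortho-metalation should occur at C8, the position flanked by the two coordinating ether oxygens (7-OMe and O1), because C6 is shielded by the non-coordinating bulky silyl ether, and the aryllithium then adds 1,2 to the N-methoxy-N-methylamide to give a chelated adduct that releases the enone only on work-up (Weinreb ketone synthesis).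

Step 10
Reactants: 15 (2E)-1-{(3R)-3-[(tert-butyldimethylsilyl)oxy]-7-methoxy-2,2-dimethyl-5-[(triisopropylsilyl)oxy]-3,4-dihydro-2H-chromen-8-yl}-3-{4-[(tert-butyldimethylsilyl)oxy]phenyl}prop-2-en-1-one
Product: 16 (2E)-1-[(3R)-3,5-dihydroxy-7-methoxy-2,2-dimethyl-3,4-dihydro-2H-chromen-8-yl]-3-(4-hydroxyphenyl)prop-2-en-1-one
Conditions: Bu4NF (3.5 equiv), AcOH (3.5 equiv), THF, 0 °C → rt
Reagents that add atoms: none
Why: Fluoride-mediated desilylation should cleave the two aryl silyl ethers quickly and the hindered secondary silyl ether more slowly, and the buffered medium leaves the chalcone intact, since the molecule has no free hydroxyl ortho to the enone that could close a flavanone.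

**Compound list**

1 | phloroglucinol (benzene-1,3,5-triol) | Oc1cc(O)cc(O)c1 | starting material
2 | 2-bromo-2-methylpropanoyl bromide | CC(C)(Br)C(Br)=O | starting material
3 | 2-bromo-2-methyl-1-(2,4,6-trihydroxyphenyl)propan-1-one | CC(C)(Br)C(=O)c1c(O)cc(O)cc1O | intermediate
4 | 4,6-dihydroxy-2,2-dimethyl-1-benzofuran-3(2H)-one | CC1(C)Oc2cc(O)cc(O)c2C1=O | intermediate
5 | 4-hydroxy-6-methoxy-2,2-dimethyl-1-benzofuran-3(2H)-one | COc1cc(O)c2c(c1)OC(C)(C)C2=O | intermediate
6 | 6-methoxy-2,2-dimethyl-4-[(triisopropylsilyl)oxy]-1-benzofuran-3(2H)-one | COc1cc(O[Si](C(C)C)(C(C)C)C(C)C)c2c(c1)OC(C)(C)C2=O | intermediate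
7 | [(6-methoxy-2,2-dimethyl-3-methylidene-2,3-dihydro-1-benzofuran-4-yl)oxy]triisopropylsilane | COc1cc(O[Si](C(C)C)(C(C)C)C(C)C)c2c(c1)OC(C)(C)C2=C | intermediate
8 | 7-methoxy-2,2-dimethyl-5-[(triisopropylsilyl)oxy]-2H-chromen-3(4H)-one | COc1cc(O[Si](C(C)C)(C(C)C)C(C)C)c2c(c1)OC(C)(C)C(=O)C2 | intermediate
9 | (3R)-7-methoxy-2,2-dimethyl-5-[(triisopropylsilyl)oxy]-3,4-dihydro-2H-chromen-3-ol | COc1cc(O[Si](C(C)C)(C(C)C)C(C)C)c2c(c1)OC(C)(C)[C@H](O)C2 | intermediate
10 | tert-butyl{[(3R)-7-methoxy-2,2-dimethyl-5-[(triisopropylsilyl)oxy]-3,4-dihydro-2H-chromen-3-yl]oxy}dimethylsilane | COc1cc(O[Si](C(C)C)(C(C)C)C(C)C)c2c(c1)OC(C)(C)[C@H](O[Si](C)(C)C(C)(C)C)C2 | intermediate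
11 | 4-[(tert-butyldimethylsilyl)oxy]benzaldehyde | O=Cc1ccc(O[Si](C)(C)C(C)(C)C)cc1 | starting material
12 | diethyl {2-[methoxy(methyl)amino]-2-oxoethyl}phosphonate | CCOP(=O)(CC(=O)N(C)OC)OCC | starting material
13 | (2E)-3-{4-[(tert-butyldimethylsilyl)oxy]phenyl}-N-methoxy-N-methylprop-2-enamide | CON(C)C(=O)/C=C/c1ccc(O[Si](C)(C)C(C)(C)C)cc1 | intermediate
14 | {(3R)-3-[(tert-butyldimethylsilyl)oxy]-7-methoxy-2,2-dimethyl-5-[(triisopropylsilyl)oxy]-3,4-dihydro-2H-chromen-8-yl}lithium | COc1cc(O[Si](C(C)C)(C(C)C)C(C)C)c2c(c1[Li])OC(C)(C)[C@H](O[Si](C)(C)C(C)(C)C)C2 | intermediate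
15 | (2E)-1-{(3R)-3-[(tert-butyldimethylsilyl)oxy]-7-methoxy-2,2-dimethyl-5-[(triisopropylsilyl)oxy]-3,4-dihydro-2H-chromen-8-yl}-3-{4-[(tert-butyldimethylsilyl)oxy]phenyl}prop-2-en-1-one | COc1cc(O[Si](C(C)C)(C(C)C)C(C)C)c2c(c1C(=O)/C=C/c1ccc(O[Si](C)(C)C(C)(C)C)cc1)OC(C)(C)[C@H](O[Si](C)(C)C(C)(C)C)C2 | intermediate
16 | (2E)-1-[(3R)-3,5-dihydroxy-7-methoxy-2,2-dimethyl-3,4-dihydro-2H-chromen-8-yl]-3-(4-hydroxyphenyl)prop-2-en-1-one | COc1cc(O)c2c(c1C(=O)/C=C/c1ccc(O)cc1)OC(C)(C)[C@H](O)C2 | target

**Step count and risks**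

Total step count: 10. Longest linear sequence: 9 steps (steps 1–7, 9 and 10, from phloroglucinol).

Steps most likely to fail:

1. Step 5. The trivalent-iodine reagent may attack the very electron-rich ring A (aryl-iodane formation or ring oxidation) in competition with the alkene, or acid-induced addition of methanol to the alkene may outrun the rearrangement. The fallback avoids both the alkene and any oxidant and sets out from ketone 6. Dibromomethyllithium (CH2Br2, lithium 2,2,6,6-tetramethylpiperidide, THF, −78 °C) should add to the non-enolisable carbonyl to give 3-(dibromomethyl)-6-methoxy-2,2-dimethyl-4-[(triisopropylsilyl)oxy]-2,3-dihydro-1-benzofuran-3-ol F1. Treatment of this carbinol with n-BuLi (2.2 equiv, −78 °C → 0 °C) removes the hydroxyl proton and exchanges one bromine. In the resulting β-oxido carbenoid the aryl carbon should migrate with loss of bromide to give the lithium enolate of the ring-enlarged ketone, and protonation returns the route at 8.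

2. Step 9. Deprotonation at C6 may compete with C8, the silyl group may migrate from oxygen to a neighbouring lithiated carbon, or the di-ortho-substituted aryllithium may add slowly or in conjugate fashion. The fallback fixes the position by electrophilic substitution and sets out from 10. One equivalent of Bu4NF at −20 °C should cleave only the aryl silyl ether to give (3R)-3-[(tert-butyldimethylsilyl)oxy]-7-methoxy-2,2-dimethyl-3,4-dihydro-2H-chromen-5-ol F2. Bu4NBr3 in CH2Cl2/MeOH should brominate para to the free phenol, that is at C8, to give (3R)-8-bromo-3-[(tert-butyldimethylsilyl)oxy]-7-methoxy-2,2-dimethyl-3,4-dihydro-2H-chromen-5-ol F3. Re-silylation (TIPSOTf, 2,6-lutidine) gives {[(3R)-8-bromo-3-[(tert-butyldimethylsilyl)oxy]-7-methoxy-2,2-dimethyl-3,4-dihydro-2H-chromen-5-yl]oxy}triisopropylsilane F4. Bromine–lithium exchange (t-BuLi, 2 equiv, Et2O, −78 °C) then returns the route at 14, which is acylated with 13 as in step 9.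

3. Step 6. Facial selectivity may be poor because both flanks of the ring ketone are substituted, and the ketone may suffer from its easy enolisation toward C4. The fallback replaces asymmetric catalysis by resolution and sets out from 8. NaBH4 in MeOH should give racemic 7-methoxy-2,2-dimethyl-5-[(triisopropylsilyl)oxy]-3,4-dihydro-2H-chromen-3-ol F5. Esterification with (S)-2-methoxy-2-phenylacetic acid (DCC, DMAP, CH2Cl2) gives two diastereomeric esters that are separated by chromatography: (3R)-7-methoxy-2,2-dimethyl-5-[(triisopropylsilyl)oxy]-3,4-dihydro-2H-chromen-3-yl (2S)-2-methoxy-2-phenylacetate F6 and its (3S)-diastereomer (3S)-7-methoxy-2,2-dimethyl-5-[(triisopropylsilyl)oxy]-3,4-dihydro-2H-chromen-3-yl (2S)-2-methoxy-2-phenylacetate F7, which is set aside. Reductive cleavage of F6 with i-Bu2AlH (CH2Cl2, −78 °C), which spares the aryl silyl ether, returns the route at 9.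

**Further compounds**

F1 | step 5 | 3-(dibromomethyl)-6-methoxy-2,2-dimethyl-4-[(triisopropylsilyl)oxy]-2,3-dihydro-1-benzofuran-3-ol | COc1cc(O[Si](C(C)C)(C(C)C)C(C)C)c2c(c1)OC(C)(C)C2(O)C(Br)Br
F2 | step 9 | (3R)-3-[(tert-butyldimethylsilyl)oxy]-7-methoxy-2,2-dimethyl-3,4-dihydro-2H-chromen-5-ol | COc1cc(O)c2c(c1)OC(C)(C)[C@H](O[Si](C)(C)C(C)(C)C)C2
F3 | step 9 | (3R)-8-bromo-3-[(tert-butyldimethylsilyl)oxy]-7-methoxy-2,2-dimethyl-3,4-dihydro-2H-chromen-5-ol | COc1cc(O)c2c(c1Br)OC(C)(C)[C@H](O[Si](C)(C)C(C)(C)C)C2
F4 | step 9 | {[(3R)-8-bromo-3-[(tert-butyldimethylsilyl)oxy]-7-methoxy-2,2-dimethyl-3,4-dihydro-2H-chromen-5-yl]oxy}triisopropylsilane | COc1cc(O[Si](C(C)C)(C(C)C)C(C)C)c2c(c1Br)OC(C)(C)[C@H](O[Si](C)(C)C(C)(C)C)C2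
F5 | step 6 | racemic 7-methoxy-2,2-dimethyl-5-[(triisopropylsilyl)oxy]-3,4-dihydro-2H-chromen-3-ol | COc1cc(O[Si](C(C)C)(C(C)C)C(C)C)c2c(c1)OC(C)(C)C(O)C2
F6 | step 6 | (3R)-7-methoxy-2,2-dimethyl-5-[(triisopropylsilyl)oxy]-3,4-dihydro-2H-chromen-3-yl (2S)-2-methoxy-2-phenylacetate | COc1cc(O[Si](C(C)C)(C(C)C)C(C)C)c2c(c1)OC(C)(C)[C@H](OC(=O)[C@@H](OC)c1ccccc1)C2
F7 | step 6 | (3S)-7-methoxy-2,2-dimethyl-5-[(triisopropylsilyl)oxy]-3,4-dihydro-2H-chromen-3-yl (2S)-2-methoxy-2-phenylacetate | COc1cc(O[Si](C(C)C)(C(C)C)C(C)C)c2c(c1)OC(C)(C)[C@@H](OC(=O)[C@@H](OC)c1ccccc1)C2
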